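**Assumption:** the SMILES is taken as drawn, i.e. (1R,4R,5S,6S,8R,9S) in daucane numbering. Ring atoms are referred to below as C1 (quaternary, Me), C2, C3, C4 (C–OH, iPr), C5 (ring-fusion H), C6 (ester), C7, C8 (Me), C9, C10. The route has not been run; selectivities are predictions.

## Retrosynthetic overview

1. Target ⇒ α-face epoxidation and C6 acylation of diol 16; the C4 carbinol ⇒ α-face isopropyl addition to a trans-fused bicyclic C4 ketone.
2. Seven-membered ring ⇒ ring-closing metathesis (C8=C9) of a C1-allyl / C6-methallyl cyclopentanone; C5–C6 ⇒ regiospecific aldol from an α-bromoketone.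
3. Quaternary C1 ⇒ Claisen [3,3] rearrangement of the vinyl ether of (R)-3-methylcyclopent-2-en-1-ol (1,3-chirality transfer, C–O → C–C).
4. That cyclopentenol ⇒ RCM of a dienol built from (R)-epichlorohydrin, the only purchased stereocentre.
5. Ring order: cyclopentene (RCM) → Claisen → cycloheptene (RCM) → epoxide.

## Route

**Step 1**
Reactants: 1, (R)-epichlorohydrin; 2, (2-methylallyl)magnesium chloride
Product: 3, (R)-2-(3-methylbut-3-en-1-yl)oxirane
Conditions: CuI (5 mol%), THF, −40 → −20 °C; then powdered NaOH, Et2O, rt (chlorohydrin not isolated)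
Reagents that add atoms: none
Why: Cu-catalysed Grignard opening at the epoxide CH2, then base closes the new epoxide onto the CH2Cl carbon; the stereocentre is never touched, so (R) is retained.

**Step 2**
Reactants: 3
Product: 4, (R)-6-methylhepta-1,6-dien-3-ol
Conditions: Me3S⁺I⁻ (3 equiv), n-BuLi, THF, −10 °C → rt
Reagents that add atoms: trimethylsulfonium iodide, C[S+](C)C.[I-]
Why: dimethylsulfonium methylide opens the terminal epoxide at CH2 and the betaine eliminates to the one-carbon-homologated allylic alcohol; the carbinol centre is retained.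

**Step 3**
Reactants: 4
Product: 5, (R)-3-methylcyclopent-2-en-1-ol
Conditions: Grubbs II (2 mol%), CH2Cl2, 40 °C; volatile, carried forward as a solution
Reagents that add atoms: none
Why: RCM of the vinyl and 1,1-disubstituted alkenes gives the trisubstituted cyclopentene with loss of ethylene; no stereocentre is involved.

**Step 4**
Reactants: 5; 6, ethyl vinyl ether
Product: 7, (R)-2-(1-methylcyclopent-2-en-1-yl)acetaldehyde
Conditions: Hg(OAc)2 (cat.), ethyl vinyl ether, reflux; then PhMe, 180 °C, sealed tube
Reagents that add atoms: none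
Why: Claisen [3,3] rearrangement of the allyl vinyl ether is suprafacial, so the new C1–C10 bond forms on the face that carried the C–O bond and the quaternary C1 is set as (R).

**Step 5**
Reactants: 7
Product: 8, (R)-3-methyl-3-(prop-2-en-1-yl)cyclopent-1-ene
Conditions: Ph3P=CH2 (from MePPh3Br, KOtBu), THF, 0 °C
Reagents that add atoms: methyltriphenylphosphonium bromide, C[P+](c1ccccc1)(c1ccccc1)c1ccccc1.[Br-]
Why: Wittig methylenation of the aldehyde gives the allyl arm needed for the later RCM; C1 is untouched.

**Step 6**
Reactants: 8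
Product: 9, (3R)-2-bromo-3-methyl-3-(prop-2-en-1-yl)cyclopentan-1-ol (trans-bromohydrin, both trans diastereomers)
Conditions: NBS (1.0 equiv), THF/H2O, −10 → 0 °C
Reagents that add atoms: N-bromosuccinimide, BrN1C(=O)CCC1=O; water, O
Why: bromohydrin formation on the more nucleophilic cis-disubstituted ring alkene, with water opening the bromonium at the carbon remote from the quaternary centre (OH at C4, Br at C5); the new centres are erased in steps 7 and 9.

**Step 7**
Reactants: 9
Product: 10, (3R)-2-bromo-3-methyl-3-(prop-2-en-1-yl)cyclopentan-1-one (C2 epimers)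
Conditions: Dess–Martin periodinane, NaHCO3, CH2Cl2, 0 °C → rt
Reagents that add atoms: none
Why: alcohol oxidation gives the α-bromoketone, a regiodefined enolate precursor at the hindered C5 position.

**Step 8**
Reactants: 11, 3-methylbut-3-en-1-ol
Product: 12, 3-methylbut-3-enal
Conditions: Dess–Martin periodinane, NaHCO3, CH2Cl2, 0 °C; used at once as a cold solution
Reagents that add atoms: none
Why: buffered oxidation avoids isomerisation of the β,γ-unsaturated aldehyde to the conjugated enal.

**Step 9**
Reactants: 10; 12
Product: 13, (2S,3R)-2-[(1S)-1-hydroxy-3-methylbut-3-en-1-yl]-3-methyl-3-(prop-2-en-1-yl)cyclopentan-1-one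
Conditions: SmI2 (2.2 equiv), THF, −78 °C; chromatography
Reagents that add atoms: none
Why: Reformatsky-type aldol — SmI2 gives the Sm(III) enolate only at C5; attack anti to the allyl arm on C1 sets C5, and the closed Zimmerman–Traxler transition state of the cyclic E-enolate gives the anti aldol at C6. Allyl versus methyl is a weak bias, so only moderate dr is expected and minor isomers are removed here or after step 10.

**Step 10**
Reactants: 13
Product: 14, (3aR,8S,8aS)-8-hydroxy-3a,6-dimethyl-3,3a,4,7,8,8a-hexahydroazulen-1(2H)-one (trans-fused; 1β-Me, 5α-H, 6α-OH)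
Conditions: Grubbs II (5 mol%), CH2Cl2 (5 mM), 40 °C
Reagents that add atoms: none
Why: RCM of the allyl and methallyl groups closes the seven-membered ring and fixes the trisubstituted C8=C9 alkene as the ring (Z) geometry; no stereocentre changes.

**Step 11**
Reactants: 14; 15, isopropylmagnesium chloride
Product: 16, (1R,3aR,8S,8aS)-3a,6-dimethyl-1-(propan-2-yl)-1,2,3,3a,4,7,8,8a-octahydroazulene-1,8-diol
Conditions: anhydrous CeCl3 (4 equiv), iPrMgCl (4 equiv), THF, −78 → 0 °C
Reagents that add atoms: none
Why: the weakly basic organocerium adds 1,2 to the hindered, enolisable C4 ketone from the α-face, opposite the β angular methyl, giving 4β-OH / 4α-iPr.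

**Step 12**
Reactants: 16; 17, 4-acetoxybenzoyl chloride
Product: 18, 6-(4-acetoxybenzoate) of the diol
Conditions: pyridine, DMAP (cat.), CH2Cl2, 0 °C → rt
Reagents that add atoms: none
Why: acylation occurs only at the secondary C6–OH (the tertiary C4–OH is inert), with retention at C6.

**Step 13**
Reactants: 18
Product: 19, O-acetyl derivative of the target (8α,9α-epoxide)
Conditions: mCPBA, NaHCO3, CH2Cl2, 0 °C
Reagents that add atoms: m-chloroperoxybenzoic acid, OOC(=O)c1cccc(Cl)c1
Why: Prilezhaev epoxidation of the only alkene from the α-face, anti to the β-axial angular methyl, sets C8 (R) and C9 (S); esters and the tertiary alcohol are unaffected.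

**Step 14**
Reactants: 19
Product: 20, target
Conditions: K2CO3 (0.2 equiv), MeOH, 0 °C (or NH3/MeOH)
Reagents that add atoms: none
Why: the aryl acetate is far more labile than the hindered secondary aroyl ester, so mild methanolysis frees the phenol; the epoxide and all stereocentres are untouched.

## Compound list

1 | (R)-epichlorohydrin | ClC[C@H]1CO1 | starting material
2 | (2-methylallyl)magnesium chloride | C=C(C)C[Mg]Cl | starting material
3 | (R)-2-(3-methylbut-3-en-1-yl)oxirane | C=C(C)CC[C@@H]1CO1 | intermediate
4 | (R)-6-methylhepta-1,6-dien-3-ol | C=C[C@H](O)CCC(C)=C | intermediate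
5 | (R)-3-methylcyclopent-2-en-1-ol | CC1=C[C@H](O)CC1 | intermediate
6 | ethyl vinyl ether | C=COCC | starting material
7 | (R)-2-(1-methylcyclopent-2-en-1-yl)acetaldehyde | O=CC[C@@]1(C)CCC=C1 | intermediate
8 | (R)-3-methyl-3-(prop-2-en-1-yl)cyclopent-1-ene | C=CC[C@@]1(C)CCC=C1 | intermediate
9 | (3R)-2-bromo-3-methyl-3-(prop-2-en-1-yl)cyclopentan-1-ol (trans-bromohydrin mixture) | C=CC[C@@]1(C)CCC(O)C1Br | intermediate
10 | (3R)-2-bromo-3-methyl-3-(prop-2-en-1-yl)cyclopentan-1-one (C2 epimers) | C=CC[C@@]1(C)CCC(=O)C1Br | intermediate
11 | 3-methylbut-3-en-1-ol | C=C(C)CCO | starting material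
12 | 3-methylbut-3-enal | C=C(C)CC=O | intermediate
13 | (2S,3R)-2-[(1S)-1-hydroxy-3-methylbut-3-en-1-yl]-3-methyl-3-(prop-2-en-1-yl)cyclopentan-1-one | C=CC[C@@]1(C)CCC(=O)[C@@H]1[C@@H](O)CC(C)=C | intermediate
14 | (3aR,8S,8aS)-8-hydroxy-3a,6-dimethyl-3,3a,4,7,8,8a-hexahydroazulen-1(2H)-one | O=C1CC[C@]2(C)CC=C(C)C[C@H](O)[C@H]21 | intermediate
15 | isopropylmagnesium chloride | CC(C)[Mg]Cl | starting material
16 | (1R,3aR,8S,8aS)-3a,6-dimethyl-1-(propan-2-yl)-1,2,3,3a,4,7,8,8a-octahydroazulene-1,8-diol | CC(C)[C@]1(O)CC[C@]2(C)CC=C(C)C[C@H](O)[C@H]21 | intermediate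
17 | 4-acetoxybenzoyl chloride | CC(=O)Oc1ccc(cc1)C(Cl)=O | starting material
18 | 6-(4-acetoxybenzoate) of the diol | CC(C)[C@]1(O)CC[C@]2(C)CC=C(C)C[C@H](OC(=O)c3ccc(OC(C)=O)cc3)[C@H]21 | intermediate
19 | O-acetyl derivative of the target | CC(C)[C@]1(O)CC[C@]2(C)C[C@@H]3O[C@]3(C)C[C@H](OC(=O)c3ccc(OC(C)=O)cc3)[C@H]21 | intermediate
20 | target | CC(C)[C@]1(O)CC[C@]2(C)C[C@@H]3O[C@]3(C)C[C@H](OC(=O)c3ccc(O)cc3)[C@H]21 | target

## Step count and risks

Total steps: 14. Longest linear sequence: 13 (steps 1–7, then 9–14); step 8 is a one-step side branch.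

Steps most likely to fail:

1. **Step 9 (C5/C6 stereocontrol in an intermolecular aldol next to a Me/allyl quaternary centre).** Fallback: stop relying on the aldol for stereochemistry. Oxidise the stereo-mixed RCM product to the bicyclic 1,3-diketone and mask C6 as its silyl enol ether. Add isopropyl to C4 from the α-face, then unmask so that C5 is protonated within the bicycle. Finally reduce C6=O with Me4NBH(OAc)3, which delivers hydride from the 4β-OH to give the 6α-alcohol.

2. **Step 6 (chemo- and regioselective bromohydrin formation on a diene).** Fallback: replace the halohydrin logic with an enone-blocking strategy. Carry the Johnson–Claisen ester, which has a single alkene, through hydroboration/oxidation and dehydrogenation to the 4,4-disubstituted cyclopent-2-enone. There only C5 can enolise, so the aldol is regiospecific. Then convert the ester to the vinyl group, run the RCM and conjugate-reduce the enone.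

3. **Step 11 (isopropyl addition to a hindered, enolisable β-hydroxy ketone; enolisation, reduction or retro-aldol).** Fallback: protect C6–OH as its TES ether and add 2-propenyllithium/CeCl3, an sp2 nucleophile that is less prone to reduction. Then saturate only the 1,1-disubstituted isopropenyl alkene (diimide or Wilkinson hydrogenation) in the presence of the ring trisubstituted alkene.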